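**Retrosynthetic overview**
1. The two aldehydes at C3 and C5 of ring A come off first. Ring B is a hexasubstituted benzene with no aromatic CH, so a late double formylation of the aryl orsellinate can only strike ring A.
2. Structural feature: ring A is an orsellinate, with the ester carbonyl on C1, the methyl on C2 and hydroxyls on C4 and C6. Its C1–C2 edge (acyl carbon plus methyl) is the triple bond of a but-2-ynoate, and C3–C4–C5–C6 with both oxygens is a 1-methoxy-1,3-bis(silyloxy)buta-1,3-diene.
3. Key disconnection: C1–C6 and C2–C3, a Diels–Alder benzannulation of the ring B ester of but-2-ynoic acid, aromatized by loss of MeOSiMe3.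
4. The crowded O–C(=O) bond between ring B (two ortho methyls) and the acyl carbon is therefore made on slim but-2-ynoic acid, before that acyl carbon gains its own two ortho substituents.
5. Ring order: ring B is present from the start (2,4,5-trimethylphenol; its OH becomes the OMe, Cl enters ortho to it, and the ester oxygen enters at the last ring CH via Br → Li → B → OH). Ring A is the only ring built.

Key step: step 8

Remark on locants: in the text ring A is counted C1 (ester-bearing), C2 (methyl-bearing), C3, C4 (OH), C5, C6 (OH); the systematic names in the compound list count ring A the other way round.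
Remark on stereochemistry: the target has no stereocentre; the double-bond geometry of 11 to 13 does not affect the outcome (11 is drawn E, either isomer serves), and the one stereocentre of 14 is formed racemic and is lost on aromatization.

**Route**

Step 1
Reactants: 1 2,4,5-trimethylphenol
Product: 2 2-chloro-3,4,6-trimethylphenol
Conditions: SO2Cl2 (1.05 equiv), i-Bu2NH (cat.), toluene, 0 °C → rt
Reagents that add atoms: sulfuryl chloride, O=S(=O)(Cl)Cl
Why: Electrophilic aromatic chlorination: the hydroxyl directs to its only unsubstituted ortho carbon (the para carbon carries a methyl), and amine-modulated SO2Cl2 in a non-polar solvent should deliver chlorine ortho to OH without attack at the methyl-bearing para carbon.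

Step 2
Reactants: 2 2-chloro-3,4,6-trimethylphenol
Product: 3 3-chloro-2-methoxy-1,4,5-trimethylbenzene
Conditions: MeI, K2CO3, DMF, 40 °C
Reagents that add atoms: iodomethane, CI
Why: Williamson ether synthesis (SN2 of the phenoxide on iodomethane); the small electrophile tolerates the chloro and methyl groups flanking the oxygen.

Step 3
Reactants: 3 3-chloro-2-methoxy-1,4,5-trimethylbenzene
Product: 4 1-bromo-4-chloro-3-methoxy-2,5,6-trimethylbenzene
Conditions: Br2 (1.05 equiv), FeBr3 (cat.), CH2Cl2, 0 °C, dark
Reagents that add atoms: bromine, BrBr
Why: Electrophilic aromatic bromination at the single remaining ring CH, which is activated by its two ortho methyl groups; Lewis-acid conditions in the dark keep the process ionic so that the benzylic positions should stay untouched.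

Step 4
Reactants: 4 1-bromo-4-chloro-3-methoxy-2,5,6-trimethylbenzene
Product: 7 4-chloro-3-methoxy-2,5,6-trimethylphenol, via aryllithium 5 (not isolated), via dimethyl arylboronate 6 (not isolated)
Conditions: n-BuLi, THF, −78 °C; B(OMe)3, −78 °C → rt; AcOH, 30% H2O2, 0 °C → rt
Reagents that add atoms: hydrogen peroxide, OO
Why: Bromine–lithium exchange (much faster than chlorine exchange or benzylic deprotonation at −78 °C) gives 5, electrophilic borylation gives 6, and peroxide oxidation of the boronate with 1,2-migration of the aryl group from boron to oxygen should place the hydroxyl exactly where bromine stood.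

Step 5
Reactants: 7 4-chloro-3-methoxy-2,5,6-trimethylphenol; 8 but-2-ynoic acid
Product: 9 4-chloro-3-methoxy-2,5,6-trimethylphenyl but-2-ynoate
Conditions: DCC (1.2 equiv), DMAP (0.1 equiv), CH2Cl2, 0 °C → rt
Reagents that add atoms: none
Why: Steglich esterification: the carbodiimide-activated acid has only a rod-like alkynyl group next to its carbonyl, so the phenol flanked by two ortho methyls can still reach it, and cold conditions with little DMAP hold back conjugate addition to the ynoate.

Step 6
Reactants: 10 methyl acetoacetate
Product: 11 methyl (E)-3-(trimethylsilyloxy)but-2-enoate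
Conditions: TMSCl, Et3N, hexane, rt
Reagents that add atoms: chlorotrimethylsilane, C[Si](C)(C)Cl
Why: Silyl enol ether formation: soft enolization of the β-keto ester by Et3N and O-silylation of the ketone enolate oxygen.

Step 7
Reactants: 11 methyl (E)-3-(trimethylsilyloxy)but-2-enoate
Product: 13 (1Z)-1-methoxy-1,3-bis(trimethylsilyloxy)buta-1,3-diene, via lithium dienolate 12 (not isolated)
Conditions: LiN(i-Pr)2, THF, −78 °C; TMSCl, −78 °C → rt; filtered under argon, used crude
Reagents that add atoms: chlorotrimethylsilane, C[Si](C)(C)Cl
Why: Deprotonation of the γ-methyl of the β-silyloxy enoate by the hindered amide gives the extended enolate 12, which TMSCl should trap on the ester oxygen (silyl ketene acetal formation) to give the moisture-sensitive diene.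

Step 8
Reactants: 9 4-chloro-3-methoxy-2,5,6-trimethylphenyl but-2-ynoate; 13 (1Z)-1-methoxy-1,3-bis(trimethylsilyloxy)buta-1,3-diene
Product: 16 4-chloro-3-methoxy-2,5,6-trimethylphenyl 2,4-dihydroxy-6-methylbenzoate (aryl orsellinate), via cyclohexadiene ketal cycloadduct 14 (not isolated), via C4 trimethylsilyl ether 15 (not isolated)
Conditions: 13 (3 equiv), xylene, 140 °C, sealed tube; then 1 M HCl, THF, rt
Reagents that add atoms: none
Why: The diene, its HOMO raised by three oxygen donors, should add to the electron-poor triple bond of 9 in a thermal, asynchronous normal-demand (4+2) cycloaddition in which its CH2 terminus bonds to the methyl-bearing β-carbon of the ynoate (forming C2–C3) and its ketene acetal carbon bonds to the α-carbon (forming C1–C6), so ring A closes as a six-membered ring by cycloaddition and not by cyclization of a chain. Cycloadduct 14 then expels MeOSiMe3 from its ketal carbon C6, the resulting dienone tautomerizes to phenol 15, and dilute HCl removes the remaining aryl silyl ether to give 16. The closest known reaction type is the Diels–Alder/eliminative aromatization of 1,1,3-trioxygenated butadienes with alkynoates, including β-alkyl ynoates at about this temperature, to give resorcylates. The only stereocentre formed, the ketal carbon of 14, is racemic and disappears on aromatization, so no stereocontrol is needed. The step needs regiocontrol, which the matched polarization of the partners secures (largest HOMO coefficient at the diene CH2 terminus, largest LUMO coefficient at the ynoate β-carbon), placing the methyl on C2 and the hydroxyls on C4 and C6. It also needs the triple bond to react in preference to the ester carbonyl, which is helped by the two ortho methyls of ring B shielding that carbonyl and by the absence of any Lewis acid.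

Step 9
Reactants: 16 4-chloro-3-methoxy-2,5,6-trimethylphenyl 2,4-dihydroxy-6-methylbenzoate
Product: 19 4-chloro-3-methoxy-2,5,6-trimethylphenyl 3,5-diformyl-2,4-dihydroxy-6-methylbenzoate (target), via C5-formyl monoaldehyde 17 (not isolated), via C3-formyl monoaldehyde 18 (not isolated)
Conditions: Cl2CHOMe (6 equiv), TiCl4 (8 equiv), CH2Cl2, 0 °C → rt; then 1 M HCl, rt
Reagents that add atoms: dichloromethyl methyl ether, COC(Cl)Cl; water, O
Why: Rieche formylation (Friedel–Crafts type): the titanium phenoxides of ring A direct the chloro(methoxy)methyl cation to C3 and C5, the only aromatic CH positions in the molecule and each ortho or para to both oxygens, while ring B is hexasubstituted and its ester has no free ortho or para site for a Fries shift, so excess reagent should carry 17 and 18 on to the dialdehyde, freed on aqueous acid work-up.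

**Compound list**
1 | 2,4,5-trimethylphenol | Cc1cc(C)c(O)cc1C | starting material
2 | 2-chloro-3,4,6-trimethylphenol | Cc1cc(C)c(O)c(Cl)c1C | intermediate
3 | 3-chloro-2-methoxy-1,4,5-trimethylbenzene | Cc1cc(C)c(OC)c(Cl)c1C | intermediate
4 | 1-bromo-4-chloro-3-methoxy-2,5,6-trimethylbenzene | Cc1c(Br)c(C)c(OC)c(Cl)c1C | intermediate
5 | (4-chloro-3-methoxy-2,5,6-trimethylphenyl)lithium | [Li]c1c(C)c(OC)c(Cl)c(C)c1C | intermediate
6 | dimethyl (4-chloro-3-methoxy-2,5,6-trimethylphenyl)boronate | COB(OC)c1c(C)c(OC)c(Cl)c(C)c1C | intermediate
7 | 4-chloro-3-methoxy-2,5,6-trimethylphenol | Cc1c(O)c(C)c(OC)c(Cl)c1C | intermediate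
8 | but-2-ynoic acid | CC#CC(=O)O | starting material
9 | 4-chloro-3-methoxy-2,5,6-trimethylphenyl but-2-ynoate | CC#CC(=O)Oc1c(C)c(OC)c(Cl)c(C)c1C | intermediate
10 | methyl acetoacetate | COC(=O)CC(C)=O | starting material
11 | methyl (E)-3-(trimethylsilyloxy)but-2-enoate | C/C(O[Si](C)(C)C)=C\C(=O)OC | intermediate
12 | lithium (1E)-1-methoxy-3-(trimethylsilyloxy)buta-1,3-dien-1-olate (same spatial arrangement as 13) | C=C(O[Si](C)(C)C)/C=C(/OC)O[Li] | intermediate
13 | (1Z)-1-methoxy-1,3-bis(trimethylsilyloxy)buta-1,3-diene | C=C(O[Si](C)(C)C)/C=C(/OC)O[Si](C)(C)C | intermediate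
14 | 4-chloro-3-methoxy-2,5,6-trimethylphenyl 6-methoxy-2-methyl-4,6-bis(trimethylsilyloxy)cyclohexa-1,4-diene-1-carboxylate (racemic) | CC1=C(C(=O)Oc2c(C)c(OC)c(Cl)c(C)c2C)C(OC)(O[Si](C)(C)C)C=C(O[Si](C)(C)C)C1 | intermediate
15 | 4-chloro-3-methoxy-2,5,6-trimethylphenyl 2-hydroxy-6-methyl-4-(trimethylsilyloxy)benzoate | Cc1cc(O[Si](C)(C)C)cc(O)c1C(=O)Oc1c(C)c(OC)c(Cl)c(C)c1C | intermediate
16 | 4-chloro-3-methoxy-2,5,6-trimethylphenyl 2,4-dihydroxy-6-methylbenzoate | Cc1cc(O)cc(O)c1C(=O)Oc1c(C)c(OC)c(Cl)c(C)c1C | intermediate
17 | 4-chloro-3-methoxy-2,5,6-trimethylphenyl 3-formyl-2,4-dihydroxy-6-methylbenzoate (formyl between the two hydroxyls) | Cc1cc(O)c(C=O)c(O)c1C(=O)Oc1c(C)c(OC)c(Cl)c(C)c1C | intermediate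
18 | 4-chloro-3-methoxy-2,5,6-trimethylphenyl 3-formyl-4,6-dihydroxy-2-methylbenzoate (formyl between methyl and hydroxyl) | Cc1c(C=O)c(O)cc(O)c1C(=O)Oc1c(C)c(OC)c(Cl)c(C)c1C | intermediate
19 | 4-chloro-3-methoxy-2,5,6-trimethylphenyl 3,5-diformyl-2,4-dihydroxy-6-methylbenzoate | COc1c(C)c(OC(=O)c2c(C)c(C=O)c(O)c(C=O)c2O)c(C)c(C)c1Cl | target

**Step count**
Total step count: 9. Longest linear sequence: 7 steps (steps 1, 2, 3, 4, 5, 8, 9); the diene branch (steps 6 and 7) joins at step 8.

**Steps most likely to fail**

1. Step 8. The cycloaddition to the β-methyl ynoate may be slower than thermal loss of the diene (silyl migration, oligomerization), or the ketene acetal end may add (2+2) to the alkyne or attack the ester carbonyl with expulsion of the ring B phenoxide. Fallback, setting out from 7 and returning at 16: commercial methyl 2,4-dihydroxy-6-methylbenzoate would be benzylated (BnBr, K2CO3, DMF) to methyl 2,4-bis(benzyloxy)-6-methylbenzoate F1 and saponified (KOH, aqueous DMSO, 90 °C) to 2,4-bis(benzyloxy)-6-methylbenzoic acid F2. F2 and phenol 7 would then be condensed with trifluoroacetic anhydride in toluene at rt; the mixed anhydride ionizes to a linear, alkoxy-stabilized acylium ion that a hindered phenol can still capture. This should give 4-chloro-3-methoxy-2,5,6-trimethylphenyl 2,4-bis(benzyloxy)-6-methylbenzoate F3, and hydrogenolysis of the two benzyl ethers (H2, 1 atm, Pd on carbon, EtOAc, rt, stopped after two equivalents of uptake to spare the aryl chloride) would return 16.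

2. Step 9. The second formylation may stall once the first formyl group and its titanium chelate have deactivated ring A, and long exposure to the Lewis acid may begin to cleave the aryl ester or the methyl ether. Fallback, setting out from 16 (or from the recovered mixture of 17 and 18) and returning at 19: a Duff reaction with excess hexamethylenetetramine in CF3CO2H at 90 °C, then 3 M HCl. The carbon is introduced by aminomethylation with iminium ions under Brønsted acid, and the benzylic amines are oxidized by internal hydride transfer before hydrolysis. This manifold is known to install two formyl groups ortho to the hydroxyl of para-hydroxybenzoates. It makes no compound that the list does not already hold.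

3. Step 5. Acyl transfer to the phenol flanked by two ortho methyls may be slower than rearrangement of the activated acid to its N-acylurea or than conjugate addition of DMAP or phenoxide to the ynoate. Fallback, setting out from 7 and returning at 9: phenol 7 would be heated with commercial 2,2,6-trimethyl-4H-1,3-dioxin-4-one in xylene at 140 °C, where acetylketene is released and trapped at the O–H bond, giving 4-chloro-3-methoxy-2,5,6-trimethylphenyl 3-oxobutanoate F4. Enolization with LiN(SiMe3)2 and triflation with Tf2O (THF, −78 °C) should give 4-chloro-3-methoxy-2,5,6-trimethylphenyl (Z)-3-(trifluoromethylsulfonyloxy)but-2-enoate F5. A second equivalent of LiN(SiMe3)2 would then remove the vinylic hydrogen anti to the triflate and eliminate it to the triple bond of 9.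

Further compounds
F1 | step 8 | methyl 2,4-bis(benzyloxy)-6-methylbenzoate | COC(=O)c1c(C)cc(OCc2ccccc2)cc1OCc1ccccc1
F2 | step 8 | 2,4-bis(benzyloxy)-6-methylbenzoic acid | Cc1cc(OCc2ccccc2)cc(OCc2ccccc2)c1C(=O)O
F3 | step 8 | 4-chloro-3-methoxy-2,5,6-trimethylphenyl 2,4-bis(benzyloxy)-6-methylbenzoate | Cc1cc(OCc2ccccc2)cc(OCc2ccccc2)c1C(=O)Oc1c(C)c(OC)c(Cl)c(C)c1C
F0 | step 9 | none | none
F4 | step 5 | 4-chloro-3-methoxy-2,5,6-trimethylphenyl 3-oxobutanoate | CC(=O)CC(=O)Oc1c(C)c(OC)c(Cl)c(C)c1C
F5 | step 5 | 4-chloro-3-methoxy-2,5,6-trimethylphenyl (Z)-3-(trifluoromethylsulfonyloxy)but-2-enoate | C/C(OS(=O)(=O)C(F)(F)F)=C/C(=O)Oc1c(C)c(OC)c(Cl)c(C)c1C
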